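Readings and results were computed on assumed constants.

Slowness is what I look at first: starting material and open intermediate stand flat from 2.50 h, yet the target creeps up and then stalls near 2.26%, the mean of the readings from that time on.

- south: starting material 0.020 M; partner 0.014 M; the very flask that is asked about, followed so far
- flask: starting material 0.020 M; partner 0.0140 M; time 30 h

south run (percent of the starting material charged)

| time / h | starting material / % | target / % | open intermediate / % |
|---|---|---|---|
| 0.500 | 71.8 | 0 | 27.7 |
| 1.33 | 63.3 | 0.8 | 35.4 |
| 2.50 | 62.1 | 2.1 | 36.0 |
| 4.00 | 61.9 | 1.8 | 34.9 |
| 5.00 | 62.5 | 2.2 | 35.8 |
| 8.00 | 61.6 | 2.9 | 35.9 |
| 10.0 | 61.6 | 2.3 | 35.8 |

(standard deviation of a reading: 0.5 percentage points)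

- the reaction counts as stopped when no species that holds the starting material changes by six tenths of a point or more over the second half of the time

- the state of affairs at 30 h: stopped, and by what, or still going (the partner has run out first / it is still moving / forward and back rates have come level / all of the starting material has reacted)
- conversion of starting material at 30 h
- amount of target at 30 h, in percent of the starting material charged
- amount of open intermediate at 30 h, in percent of the starting material charged

The open intermediate holds steady while the target stalls, so I take the rate of target to follow something unread, and my candidate is the partner, dying away exponentially by a path of its own. Integrating such a rate gives ceiling = early rate × mean life. The reading of 0.8% at 1.33 h then gives a mean life of 3.76 h, a rough figure, since the scatter of 0.5 percentage points is large against that reading. This life is shorter than the 30 h asked about, so on my reckoning 0.0341% of the partner's charge remains then.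

If the rate scales with the partner and the life does not depend on its charge, the ceiling scales with the charge. So I carry the target yield per partner, the ceiling divided by the molarity of partner charged: 1.61 /M. A neighbouring flask looks the same but holds 0.056 M of partner instead of 0.0140 M. I expect both to end when the partner's life is over, this flask at 2.25% of target and the neighbour at 9.04%.

The forecast says forward and back rates have come level, with conversion 38.1%, target 2.4% and open intermediate 35.7%, holding that “the step to target also looks reversible”. My reckoning differs from it on the ending.

The flask gives the partner has run out first, with 0% of the partner left, conversion 38.2%, target 2.18% and open intermediate 35.8%.

    partner → second intermediate (k = 2.52 × 10⁻⁴ /s)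
    second intermediate → decomposed reagent (k = 0.00131 /s)
    open intermediate + second intermediate → target (k = 0.00757 /M/s)
    starting material ⇌ open intermediate (K = 0.580, k = 2.97 × 10⁻⁴ /s)
    partner + target → over-reaction product (k = 0.00443 /M/s)

In this flask the partner is the limiting reagent, with 0% of it left, and my 2.25% of target stands against 2.18%. Conversion in this flask stands at 38.2% mainly because of the way back from open intermediate to starting material: in the run with that step taken away, conversion reaches 100%. In the neighbour my 9.04% stands against 6.42% of target, with 2.60% of over-reaction product beside it.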